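Everything rests on making the benzene ring last: its C2–C3, C4–C5 and C5–C6 bonds are disconnected to a 3-alkylcyclobutenone and methoxyacetylene. The arene is a 1,3,5-trisubstituted ring with the side chain on C1, OMe on C3, free OH on C5 and hydrogen on C2, C4 and C6. A thermal Danheiser benzannulation gives this pattern, with the two oxygens already told apart, in one operation. Its precursor is an (R)-3-(2-acetoxytridecyl)cyclobutenone whose remote hydroxyl is benzyl-protected. The stereocenter comes from (R)-epichlorohydrin and the acetate is installed before the ring is built, so only a hydrogenolysis follows.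

Key step: step 8

Remark: the remote primary hydroxyl is carried as a benzyl ether, not a silyl ether, because Cl3CCOCl/ZnCl2 in step 5 can cleave silyl ethers acylatively and a benzyl ether allows a neutral last step; the acetoxy carbon is (R) in 3, 5–10 and 14–19 because no bond to it is ever broken; 1, 3 and 11 are commercial.

Step 1
Reactants: 1 10-bromodecan-1-ol
Product: 2 benzyl 10-bromodecyl ether
Conditions: BnOC(=NH)CCl3 (1.3 equiv), TfOH (5 mol%), CH2Cl2/cyclohexane, 0 °C to rt
Reagents that add atoms: benzyl 2,2,2-trichloroacetimidate, N=C(OCc1ccccc1)C(Cl)(Cl)Cl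
Why: Acid-catalysed O-benzylation with a trichloroacetimidate donor needs no base, so the primary bromide cannot enter a competing Williamson reaction and only the hydroxyl is capped.

Step 2
Reactants: 2 benzyl 10-bromodecyl ether; 3 (R)-epichlorohydrin
Product: 5 (R)-13-(benzyloxy)-1-chlorotridecan-2-ol, via Grignard reagent 4 (not isolated)
Conditions: Mg turnings, THF, 45 °C; then CuI (10 mol%), 3 (0.85 equiv), THF, −40 to −20 °C; then 1 M HCl, 0 °C
Reagents that add atoms: none
Why: Copper-catalysed Grignard opening of an epoxide is an SN2 attack at the unsubstituted ring carbon and is faster than displacement of the primary chloride, so the chlorohydrin should form with the stereocenter of 3, which is not a reacting center, carried over as (R).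

Step 3
Reactants: 5 (R)-13-(benzyloxy)-1-chlorotridecan-2-ol
Product: 7 (R)-15-(benzyloxy)pentadec-1-yn-4-ol, via epoxide 6 (not isolated)
Conditions: LiC≡CH·H2NCH2CH2NH2 (3.5 equiv), DMSO/THF, 0 °C to rt; then H2O
Reagents that add atoms: lithium acetylide–ethylenediamine complex, [Li+].[C-]#C.NCCN
Why: One equivalent of acetylide deprotonates the chlorohydrin, whose alkoxide closes to terminal epoxide 6 by intramolecular Williamson displacement at CH2Cl, and further acetylide opens 6 at its CH2 carbon (epoxide alkynylation), so the C–O bond of the stereocenter is never broken and (R) is kept.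

Step 4
Reactants: 7 (R)-15-(benzyloxy)pentadec-1-yn-4-ol
Product: 8 (R)-15-(benzyloxy)pentadec-1-yn-4-yl acetate
Conditions: Ac2O, pyridine, DMAP (cat.), CH2Cl2, 0 °C to rt
Reagents that add atoms: acetic anhydride, CC(=O)OC(C)=O
Why: DMAP-catalysed acylation of an unhindered secondary alcohol occurs at oxygen only, so the configuration is retained and the alcohol is masked before the acid chloride of step 5 is introduced.

Step 5
Reactants: 8 (R)-15-(benzyloxy)pentadec-1-yn-4-yl acetate
Product: 9 (R)-13-(benzyloxy)-1-(4,4-dichloro-3-oxocyclobut-1-en-1-yl)tridecan-2-yl acetate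
Conditions: Cl3CCOCl (2.5 equiv, slow addition), Zn(Cu) couple (3 equiv), Et2O/DME, rt; filtered through Celite and used crude
Reagents that add atoms: trichloroacetyl chloride, O=C(Cl)C(Cl)(Cl)Cl
Why: Dichloroketene generated by zinc reduction of the acid chloride adds to the terminal alkyne in a [2+2] cycloaddition, its carbonyl carbon bonding to the terminal CH, which gives the 3-substituted 4,4-dichlorocyclobutenone; DME ties up ZnCl2 so that the benzyl ether and the acetate should survive.

Step 6
Reactants: 9 (R)-13-(benzyloxy)-1-(4,4-dichloro-3-oxocyclobut-1-en-1-yl)tridecan-2-yl acetate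
Product: 10 (R)-3-[2-acetoxy-13-(benzyloxy)tridecyl]cyclobut-2-en-1-one
Conditions: Zn dust (5 equiv), AcOH, TMEDA, EtOH, 0 °C to rt
Reagents that add atoms: none
Why: Buffered zinc reduction of the α,α-dichloroketone (reductive dehalogenation) removes both chlorines without reducing the enone or touching the ester and ether, and any 2,4-dichloro isomer formed by allylic chloride shift would converge on the same product.

Step 7
Reactants: 11 chloroacetaldehyde dimethyl acetal
Product: 13 methoxyacetylene, via sodium methoxyacetylide 12 (not isolated)
Conditions: NaNH2 (3.1 equiv), liquid NH3, −33 °C; then cold saturated aqueous NaCl, −20 °C; distilled into a −78 °C trap and kept as a cold toluene solution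
Reagents that add atoms: none
Why: Amide base removes methanol and HCl by two successive β-eliminations and deprotonates the resulting alkyne to its sodium salt, which is protonated on aqueous quench; this is the classical preparation of alkoxyacetylenes from α-chloroacetals.

Step 8
Reactants: 10 (R)-3-[2-acetoxy-13-(benzyloxy)tridecyl]cyclobut-2-en-1-one; 13 methoxyacetylene
Product: 18 (R)-13-(benzyloxy)-1-(3-hydroxy-5-methoxyphenyl)tridecan-2-yl acetate, via vinylketene 14 (not isolated), via 4-vinylcyclobutenone 15 (not isolated), via dienylketene 16 (not isolated), via cyclohexadienone 17 (not isolated)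
Conditions: 13 (3 equiv), toluene, sealed tube, 80 °C, then 110 °C
Reagents that add atoms: none
Why: On warming, cyclobutenone 10 should undergo conrotatory 4π ring opening to vinylketene 14, whose C=C=O unit engages methoxyacetylene in a [2+2] cycloaddition to give 15; a second 4π opening unveils dienylketene 16, 6π electrocyclization closes cyclohexadienone 17 and enolization furnishes phenol 18. This is the Danheiser benzannulation, an established reaction of 3-alkylcyclobutenones with alkoxyacetylenes. The one ring formed, the benzene ring, is closed by the thermally allowed disrotatory 6π electrocyclization that joins the ketene carbon (arene C5) to the former ring CH2 (arene C6), after the [2+2] event has made C4–C5 and C2–C3. No stereocenter is created, and the (R) acetoxy carbon lies outside the pericyclic array in a neutral medium, so it should pass through unchanged. Only one orientation of the [2+2] event is acceptable, terminal alkyne CH to the ketene carbonyl carbon and the oxygen-bearing alkyne carbon to the ketene α-carbon; the donor oxygen makes the terminal carbon the nucleophile and the ketene carbonyl carbon is the electrophile, so this is the inherent orientation and it places OMe meta to both OH and the chain. The ketene oxygen emerges as the free phenol and the alkyne oxygen as the methyl ether, so no phenol protection is needed.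

Step 9
Reactants: 18 (R)-13-(benzyloxy)-1-(3-hydroxy-5-methoxyphenyl)tridecan-2-yl acetate
Product: 19 (R)-13-hydroxy-1-(3-hydroxy-5-methoxyphenyl)tridecan-2-yl acetate
Conditions: H2 (1 atm), 10% Pd/C, EtOAc, rt
Reagents that add atoms: none
Why: Palladium-catalysed hydrogenolysis cleaves the benzylic C–O bond of the primary benzyl ether under neutral conditions that leave the phenol, the aryl methyl ether and the non-benzylic secondary acetate intact.

Compound list
1 | 10-bromodecan-1-ol | OCCCCCCCCCCBr | starting material
2 | benzyl 10-bromodecyl ether | BrCCCCCCCCCCOCc1ccccc1 | intermediate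
3 | (R)-epichlorohydrin, (R)-2-(chloromethyl)oxirane | ClC[C@H]1CO1 | starting material
4 | 10-(benzyloxy)decylmagnesium bromide (Grignard reagent, not isolated) | Br[Mg]CCCCCCCCCCOCc1ccccc1 | intermediate
5 | (R)-13-(benzyloxy)-1-chlorotridecan-2-ol | ClC[C@H](O)CCCCCCCCCCCOCc1ccccc1 | intermediate
6 | (R)-2-[11-(benzyloxy)undecyl]oxirane (not isolated) | C1O[C@@H]1CCCCCCCCCCCOCc1ccccc1 | intermediate
7 | (R)-15-(benzyloxy)pentadec-1-yn-4-ol | C#CC[C@H](O)CCCCCCCCCCCOCc1ccccc1 | intermediate
8 | (R)-15-(benzyloxy)pentadec-1-yn-4-yl acetate | C#CC[C@@H](CCCCCCCCCCCOCc1ccccc1)OC(C)=O | intermediate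
9 | (R)-13-(benzyloxy)-1-(4,4-dichloro-3-oxocyclobut-1-en-1-yl)tridecan-2-yl acetate | O=C1C=C(C[C@@H](CCCCCCCCCCCOCc2ccccc2)OC(C)=O)C1(Cl)Cl | intermediate
10 | (R)-3-[2-acetoxy-13-(benzyloxy)tridecyl]cyclobut-2-en-1-one | O=C1C=C(C[C@@H](CCCCCCCCCCCOCc2ccccc2)OC(C)=O)C1 | intermediate
11 | chloroacetaldehyde dimethyl acetal, 2-chloro-1,1-dimethoxyethane | COC(CCl)OC | starting material
12 | sodium methoxyacetylide (not isolated) | COC#[C-].[Na+] | intermediate
13 | methoxyacetylene | COC#C | intermediate
14 | vinylketene, (R)-16-(benzyloxy)-3-methylidene-1-oxohexadec-1-en-5-yl acetate (not isolated) | O=C=CC(=C)C[C@@H](CCCCCCCCCCCOCc1ccccc1)OC(C)=O | intermediate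
15 | 4-vinylcyclobutenone, (R)-15-(benzyloxy)-2-(2-methoxy-4-oxocyclobut-2-en-1-yl)pentadec-1-en-4-yl acetate, both epimers at the ring CH (not isolated) | COC1=CC(=O)C1C(=C)C[C@@H](CCCCCCCCCCCOCc1ccccc1)OC(C)=O | intermediate
16 | dienylketene, (R)-18-(benzyloxy)-3-methoxy-5-methylidene-1-oxooctadeca-1,3-dien-7-yl acetate, ketene CH and C5 cis across C3=C4 (not isolated) | O=C=C/C(OC)=C\C(=C)C[C@@H](CCCCCCCCCCCOCc1ccccc1)OC(C)=O | intermediate
17 | cyclohexadienone, (R)-13-(benzyloxy)-1-(3-methoxy-5-oxocyclohexa-1,3-dien-1-yl)tridecan-2-yl acetate (not isolated) | O=C1C=C(OC)C=C(C[C@@H](CCCCCCCCCCCOCc2ccccc2)OC(C)=O)C1 | intermediate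
18 | (R)-13-(benzyloxy)-1-(3-hydroxy-5-methoxyphenyl)tridecan-2-yl acetate | COc1cc(O)cc(C[C@@H](CCCCCCCCCCCOCc2ccccc2)OC(C)=O)c1 | intermediate
19 | (R)-13-hydroxy-1-(3-hydroxy-5-methoxyphenyl)tridecan-2-yl acetate | COc1cc(O)cc(C[C@@H](CCCCCCCCCCCO)OC(C)=O)c1 | target

Total step count: 9.
Longest linear sequence: 8 steps (steps 1–6, 8 and 9, from 10-bromodecan-1-ol 1); step 7 is a one-step branch.

Steps most likely to fail

Step 8. The freshly formed phenol may be acylated by vinylketene that has not yet met the alkyne, the volatile ynol ether may escape or oligomerise before it is captured, and long heating may eliminate acetic acid from the side chain. The fallback gives up ring construction and attaches a preformed arene to the same chiral chain. It sets out from chlorohydrin 5, which NaOH in aqueous THF should close to epoxide 6, now isolated. Commercial 3-bromo-5-methoxyphenol is benzylated (BnBr, K2CO3, DMF) to give 1-(benzyloxy)-3-bromo-5-methoxybenzene F1. Mg in THF converts it into 3-(benzyloxy)-5-methoxyphenylmagnesium bromide F2, which with CuI (10 mol%) at −30 °C should open 6 at its CH2 carbon to give (R)-13-(benzyloxy)-1-[3-(benzyloxy)-5-methoxyphenyl]tridecan-2-ol F3. Ac2O/pyridine/DMAP should then give (R)-13-(benzyloxy)-1-[3-(benzyloxy)-5-methoxyphenyl]tridecan-2-yl acetate F4. H2 over Pd/C in EtOAc removes both benzyl groups, and the fallback comes back to the route at target 19.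

Step 5. Dichloroketene may oligomerise faster than it adds to the unactivated alkyne, and the acid chloride together with ZnCl2 may attack the benzyl ether or the acetate. The fallback is a keteniminium [2+2] cycloaddition, which needs neither zinc nor chlorine. It sets out from alkyne 8. N,N-Dimethylacetamide, Tf2O and 2,4,6-collidine in 1,2-dichloroethane at reflux generate N,N-dimethylketeniminium triflate, which should add to the alkyne with the same regiochemistry to give (R)-N-{3-[2-acetoxy-13-(benzyloxy)tridecyl]cyclobut-2-en-1-ylidene}-N-methylmethanaminium trifluoromethanesulfonate F5. Hydrolysis with aqueous NaHCO3 should release cyclobutenone 10, where the fallback rejoins the route; step 6 is then not needed.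

Step 3. Ring closure and alkynylation in one pot may stall at the epoxide, or the strongly basic medium may consume material in side reactions. The fallback separates the two events and activates the epoxide with a Lewis acid instead of relying on a bare acetylide in DMSO. It sets out from chlorohydrin 5, which NaOH in aqueous THF converts into isolated epoxide 6. Lithium (trimethylsilyl)acetylide, made from ethynyltrimethylsilane and n-BuLi, with BF3·OEt2 in THF at −78 °C should open 6 at the terminal carbon to give (R)-15-(benzyloxy)-1-(trimethylsilyl)pentadec-1-yn-4-ol F6. K2CO3 in MeOH removes the silyl group, and the fallback rejoins the route at alkynol 7.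

Further compounds
F1 | step 8 | 1-(benzyloxy)-3-bromo-5-methoxybenzene | COc1cc(Br)cc(OCc2ccccc2)c1
F2 | step 8 | 3-(benzyloxy)-5-methoxyphenylmagnesium bromide | COc1cc([Mg]Br)cc(OCc2ccccc2)c1
F3 | step 8 | (R)-13-(benzyloxy)-1-[3-(benzyloxy)-5-methoxyphenyl]tridecan-2-ol | COc1cc(OCc2ccccc2)cc(C[C@H](O)CCCCCCCCCCCOCc2ccccc2)c1
F4 | step 8 | (R)-13-(benzyloxy)-1-[3-(benzyloxy)-5-methoxyphenyl]tridecan-2-yl acetate | COc1cc(OCc2ccccc2)cc(C[C@@H](CCCCCCCCCCCOCc2ccccc2)OC(C)=O)c1
F5 | step 5 | (R)-N-{3-[2-acetoxy-13-(benzyloxy)tridecyl]cyclobut-2-en-1-ylidene}-N-methylmethanaminium trifluoromethanesulfonate | C[N+](C)=C1C=C(C[C@@H](CCCCCCCCCCCOCc2ccccc2)OC(C)=O)C1.[O-]S(=O)(=O)C(F)(F)F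
F6 | step 3 | (R)-15-(benzyloxy)-1-(trimethylsilyl)pentadec-1-yn-4-ol | C[Si](C)(C)C#CC[C@H](O)CCCCCCCCCCCOCc1ccccc1
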